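Everything rests on treating ring A as a ring still to be built. Its ether carbon A C2 lies between the hydroxylated carbons A C1 and A C3, which is the pattern of the central carbon and the two ester carbons of an aryloxymalonate. The crowded A C2–O–B C1 ether is therefore made first, by alkylating an unhindered phenol. The resulting dimethyl malonate, bearing the 4-(benzyloxy)-3,5-dimethoxyphenoxy group of ring B, is condensed with dimethyl 3-oxopentanedioate in a [3+3] double Claisen reaction that forms A C1–C6 and A C3–C4, closes ring A and aromatises in one operation. Copper-mediated couplings of three blocks (AB, CD, EFG) and a seventeen-fold demethylation complete the route.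

Key step: step 4

Remark on lettering: rings A to G run along the chain from the 2,4,6-trihydroxyphenyl end.
- Ether oxygens sit on A C2, B C1/C4, C C1/C2, D C1/C4, E C1/C2, F C1/C4 and G C1, with the lower locant facing ring A.
- Hydroxyls sit on A C1/C3/C5, B C3/C5, C C3/C4/C5, D C3/C5, E C3/C5, F C3/C5 and G C3/C4/C5.

Remark on the chemistry (assumption): the target has no stereocentre and rotation about the ether bonds is taken as free, so names and SMILES carry no descriptors.

Remark on design:
- All phenols travel as methyl ethers. Benzyl marks only the two phenols (B C4–OH, D C4–OH) that must be unmasked for coupling.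
- Every coupling pairs a di-ortho-oxygenated phenol as nucleophile with an aryl halide or arylboronic acid.
- Boronic acid couplings at room temperature are used wherever a halide must survive for a later union.

Step 1
Reactants: 1 syringaldehyde (4-hydroxy-3,5-dimethoxybenzaldehyde)
Product: 2 4-(benzyloxy)-3,5-dimethoxybenzaldehyde
Conditions: BnBr, K2CO3, DMF, 60 °C
Reagents that add atoms: benzyl bromide, BrCc1ccccc1
Why: Williamson ether synthesis on an acidic para-formyl phenol with a benzylic bromide is routine, and benzyl is chosen because it survives methoxide and hot alkali yet can later be removed beside methyl ethers.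

Step 2
Reactants: 2 4-(benzyloxy)-3,5-dimethoxybenzaldehyde
Product: 4 4-(benzyloxy)-3,5-dimethoxyphenol, via aryl formate 3 (not isolated)
Conditions: mCPBA, CH2Cl2, 0 °C to rt; aq NaHCO3 wash; K2CO3 (cat.), MeOH, rt
Reagents that add atoms: mCPBA (3-chloroperoxybenzoic acid), OOC(=O)c1cccc(Cl)c1
Why: Baeyer–Villiger oxidation of a benzaldehyde carrying a para alkoxy donor proceeds with aryl migration, and transesterification of the formate with methanol frees the unhindered B C1 phenol.

Step 3
Reactants: 4 4-(benzyloxy)-3,5-dimethoxyphenol; 5 dimethyl chloromalonate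
Product: 6 dimethyl 2-[4-(benzyloxy)-3,5-dimethoxyphenoxy]malonate
Conditions: K2CO3, acetone, reflux
Reagents that add atoms: none
Why: Williamson-type SN2 displacement of chloride from the doubly activated malonate carbon by an unhindered phenoxide is the standard entry to aryloxymalonates and fixes the A C2–O–B C1 ether before ring A exists.

Step 4
Reactants: 6 dimethyl 2-[4-(benzyloxy)-3,5-dimethoxyphenoxy]malonate; 7 dimethyl 3-oxopentanedioate
Product: 9 dimethyl 5-[4-(benzyloxy)-3,5-dimethoxyphenoxy]-2,4,6-trihydroxybenzene-1,3-dicarboxylate, via open-chain triester 8 (not isolated)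
Conditions: 7 (1.5 equiv), NaOMe (1.5 equiv), MeOH, 0 °C; added slowly to 6 in toluene at 110 °C with MeOH distilling off; second NaOMe charge (2 equiv), 110 °C, argon; cold 1 M HCl
Reagents that add atoms: none
Why: Proposed new method: the sodium enolate of 7, the more acidic partner, so that 6 stays largely un-ionised and electrophilic at the start, attacks one ester of 6 and expels methoxide to give 8 (bond A C3–C4), whose free CH2 carbanion then attacks the second malonate ester in a 6-exo-trig Dieckmann-type closure (bond A C1–C6), and threefold enolisation delivers the arene as its sodium phenoxide. The closest known reaction type is the Baeyer phloroglucinol synthesis, in which sodium alkoxide condenses malonic and 3-oxoglutaric-type esters to phloroglucinol carboxylates, whereas aryloxymalonates are established 1,3-bis-electrophiles only towards N,N-dinucleophiles such as amidines, so the pairing with a C,C-dinucleophile is the untested part. Every acyl transfer is reversible under methoxide but the aromatic polyanion is not, and methanol is distilled out, so O-acylated pyranone isomers and the one alternative six-membered carbocycle (A C2 carbanion onto the distal ester, a quaternary trione that cannot aromatise) are re-opened and drained into 9. The selectivity needed is crossed C-acylation over self-condensation of 7, and it is secured by keeping 7 fully enolised so that its ketone is masked, by feeding it slowly so that 6 is always in local excess, and by the inductive activation of the esters of 6 by the aryloxy group. Both partners are symmetric and the alkoxide matches the esters, so no regiochemical or ester-scrambling question arises, and no stereocentre is formed.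

Step 5
Reactants: 9 dimethyl 5-[4-(benzyloxy)-3,5-dimethoxyphenoxy]-2,4,6-trihydroxybenzene-1,3-dicarboxylate
Product: 11 2-[4-(benzyloxy)-3,5-dimethoxyphenoxy]benzene-1,3,5-triol, via isophthalic diacid 10 (not isolated)
Conditions: 4 M aq KOH (degassed), reflux, argon; then HCl to pH 1, 60 °C
Reagents that add atoms: none
Why: Ester saponification followed by protodecarboxylation of a 2,4,6-trihydroxybenzoic acid, which loses CO2 readily through its keto tautomer, is the classical end of the phloroglucinol synthesis, and aryl, benzyl and methyl ethers are inert to hot alkali.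

Step 6
Reactants: 11 2-[4-(benzyloxy)-3,5-dimethoxyphenoxy]benzene-1,3,5-triol
Product: 12 2-(benzyloxy)-1,3-dimethoxy-5-(2,4,6-trimethoxyphenoxy)benzene
Conditions: Me2SO4 (4 equiv), K2CO3, acetone, reflux, argon
Reagents that add atoms: dimethyl sulfate, COS(=O)(=O)OC
Why: Williamson-type O-methylation with the hard electrophile dimethyl sulfate and K2CO3 in acetone is the standard way to permethylate phloroglucinols while keeping C-methylation low.

Step 7
Reactants: 12 2-(benzyloxy)-1,3-dimethoxy-5-(2,4,6-trimethoxyphenoxy)benzene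
Product: 13 2,6-dimethoxy-4-(2,4,6-trimethoxyphenoxy)phenol (block AB)
Conditions: H2 (1 atm), 10% Pd/C, EtOAc–MeOH, rt
Reagents that add atoms: none
Why: Catalytic hydrogenolysis cleaves only the benzylic C–O bond, leaves methyl and diaryl ethers intact and frees the B C4 phenol.

Step 8
Reactants: 14 4-bromo-2,6-dimethoxyphenol
Product: 15 2-(benzyloxy)-5-bromo-1,3-dimethoxybenzene
Conditions: BnBr, K2CO3, DMF, rt
Reagents that add atoms: benzyl bromide, BrCc1ccccc1
Why: Williamson ether synthesis masks the D C4 oxygen with the same removable group as in ring B and leaves the aryl bromide untouched.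

Step 9
Reactants: 15 2-(benzyloxy)-5-bromo-1,3-dimethoxybenzene
Product: 18 [4-(benzyloxy)-3,5-dimethoxyphenyl]boronic acid, via aryllithium 16 (not isolated), via lithium triisopropoxyborate 17 (not isolated)
Conditions: n-BuLi, THF, −78 °C; B(OiPr)3, −78 °C to rt; 1 M HCl
Reagents that add atoms: triisopropyl borate, CC(C)OB(OC(C)C)OC(C)C; water, O
Why: Bromine–lithium exchange outruns ring or benzylic deprotonation at −78 °C, and trapping with a borate ester followed by acidic hydrolysis is the standard boronic acid synthesis.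

Step 10
Reactants: 19 2,3,4-trimethoxybenzaldehyde
Product: 21 2,3,4-trimethoxyphenol, via aryl formate 20 (not isolated)
Conditions: mCPBA, CH2Cl2, 0 °C to rt; aq NaHCO3 wash; K2CO3 (cat.), MeOH, rt
Reagents that add atoms: mCPBA (3-chloroperoxybenzoic acid), OOC(=O)c1cccc(Cl)c1
Why: Baeyer–Villiger oxidation with aryl migration is favoured by the ortho and para methoxy donors, and methanolysis of the formate gives the phenol that becomes the C C2 oxygen.

Step 11
Reactants: 21 2,3,4-trimethoxyphenol
Product: 22 6-iodo-2,3,4-trimethoxyphenol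
Conditions: NIS (1.0 equiv), TsOH·H2O (10 mol %), MeCN, 0 °C, dark
Reagents that add atoms: N-iodosuccinimide, O=C1CCC(=O)N1I
Why: Electrophilic aromatic iodination is steered by the free hydroxyl, the strongest donor, to its only open ortho position C6 of 21 (the para position is blocked), a site that is also para to the C3 methoxy group.

Step 12
Reactants: 22 6-iodo-2,3,4-trimethoxyphenol; 18 [4-(benzyloxy)-3,5-dimethoxyphenyl]boronic acid
Product: 23 2-[4-(benzyloxy)-3,5-dimethoxyphenoxy]-1-iodo-3,4,5-trimethoxybenzene (block CD)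
Conditions: Cu(OAc)2 (1 equiv), pyridine (5 equiv), 4 Å MS, CH2Cl2, dry air (terminal oxidant), rt
Reagents that add atoms: none
Why: Chan–Lam coupling joins di-ortho-substituted halophenols to unhindered arylboronic acids at room temperature, where the aryl iodide needed for step 18 does not react.

Step 13
Reactants: 14 4-bromo-2,6-dimethoxyphenol; 24 (3,4,5-trimethoxyphenyl)boronic acid
Product: 25 5-bromo-1,3-dimethoxy-2-(3,4,5-trimethoxyphenoxy)benzene (block FG)
Conditions: Cu(OAc)2 (1 equiv), pyridine (5 equiv), 4 Å MS, CH2Cl2, dry air (terminal oxidant), rt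
Reagents that add atoms: none
Why: Chan–Lam coupling forms the F C4–O–G C1 ether from two catalogue compounds and spares the para bromide, which also blocks oxidative para coupling of the phenol.

Step 14
Reactants: 25 5-bromo-1,3-dimethoxy-2-(3,4,5-trimethoxyphenoxy)benzene
Product: 28 [3,5-dimethoxy-4-(3,4,5-trimethoxyphenoxy)phenyl]boronic acid, via aryllithium 26 (not isolated), via lithium triisopropoxyborate 27 (not isolated)
Conditions: n-BuLi, THF, −78 °C; B(OiPr)3, −78 °C to rt; 1 M HCl
Reagents that add atoms: triisopropyl borate, CC(C)OB(OC(C)C)OC(C)C; water, O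
Why: Bromine–lithium exchange and borate trapping convert the unhindered F C1 bromide into the boronic acid, and only ethers are present as spectators.

Step 15
Reactants: 28 [3,5-dimethoxy-4-(3,4,5-trimethoxyphenoxy)phenyl]boronic acid; 29 5-bromovanillin (3-bromo-4-hydroxy-5-methoxybenzaldehyde)
Product: 30 3-bromo-4-[3,5-dimethoxy-4-(3,4,5-trimethoxyphenoxy)phenoxy]-5-methoxybenzaldehyde
Conditions: Cu(OAc)2 (1 equiv), pyridine (5 equiv), 4 Å MS, CH2Cl2, dry air (terminal oxidant), rt; 28 in 1.5-fold excess
Reagents that add atoms: none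
Why: Chan–Lam coupling works well with acidic, oxidation-resistant ortho-halophenols and tolerates both the formyl group and the bromide, so ring E arrives with E C1–Br and the latent E C5 oxygen in place.

Step 16
Reactants: 30 3-bromo-4-[3,5-dimethoxy-4-(3,4,5-trimethoxyphenoxy)phenoxy]-5-methoxybenzaldehyde
Product: 32 3-bromo-4-[3,5-dimethoxy-4-(3,4,5-trimethoxyphenoxy)phenoxy]-5-methoxyphenol, via aryl formate 31 (not isolated)
Conditions: mCPBA (1.2 equiv), CH2Cl2, 0 °C to rt; aq NaHCO3 wash; K2CO3 (cat.), MeOH, rt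
Reagents that add atoms: mCPBA (3-chloroperoxybenzoic acid), OOC(=O)c1cccc(Cl)c1
Why: Baeyer–Villiger oxidation of a 4-aryloxybenzaldehyde goes with aryl migration thanks to the para oxygen donor, the bromide is inert to peracid, and methanolysis gives the E C5 phenol.

Step 17
Reactants: 32 3-bromo-4-[3,5-dimethoxy-4-(3,4,5-trimethoxyphenoxy)phenoxy]-5-methoxyphenol
Product: 33 1-bromo-2-[3,5-dimethoxy-4-(3,4,5-trimethoxyphenoxy)phenoxy]-3,5-dimethoxybenzene (block EFG)
Conditions: MeI, K2CO3, acetone, reflux
Reagents that add atoms: iodomethane, CI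
Why: Williamson methylation of an unhindered phenol with no other acidic site is unproblematic.

Step 18
Reactants: 13 2,6-dimethoxy-4-(2,4,6-trimethoxyphenoxy)phenol; 23 2-[4-(benzyloxy)-3,5-dimethoxyphenoxy]-1-iodo-3,4,5-trimethoxybenzene
Product: 34 2-(benzyloxy)-5-{6-[2,6-dimethoxy-4-(2,4,6-trimethoxyphenoxy)phenoxy]-2,3,4-trimethoxyphenoxy}-1,3-dimethoxybenzene (rings A–D)
Conditions: CuI (20 mol %), picolinic acid (40 mol %), K3PO4 (2 equiv), DMSO, 90 °C, argon
Reagents that add atoms: none
Why: The ligand-accelerated Ullmann ether synthesis with picolinic acid is suited to di-ortho-substituted phenols and ortho-substituted aryl halides, and the iodide was chosen for ring C because its carbon is the more electron-rich of the two hindered coupling sites.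

Step 19
Reactants: 34 rings A–D benzyl ether
Product: 35 4-{6-[2,6-dimethoxy-4-(2,4,6-trimethoxyphenoxy)phenoxy]-2,3,4-trimethoxyphenoxy}-2,6-dimethoxyphenol (rings A–D phenol)
Conditions: H2 (1 atm), 10% Pd/C, EtOAc–MeOH, rt
Reagents that add atoms: none
Why: Catalytic hydrogenolysis removes the single benzyl group, no halogen is left in the molecule, and the D C4 phenol is set free.

Step 20
Reactants: 35 rings A–D phenol; 33 1-bromo-2-[3,5-dimethoxy-4-(3,4,5-trimethoxyphenoxy)phenoxy]-3,5-dimethoxybenzene
Product: 36 heptadeca-O-methyl ether of the target (rings A–G, all seventeen phenols as OMe)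
Conditions: 33 (1.3 equiv), CuI (20 mol %), picolinic acid (40 mol %), K3PO4 (2 equiv), DMSO, 110 °C, argon
Reagents that add atoms: none
Why: The same Ullmann ether synthesis closes the D C4–O–E C1 bond, the E C1 bromide carrying only meta methoxy groups, which withdraw inductively and do not enrich the reacting carbon.

Step 21
Reactants: 36 heptadeca-O-methyl ether of the target
Product: 37 CNP0351377.0 (target, seventeen free phenols)
Conditions: BBr3 (40 equiv), CH2Cl2, −78 °C to rt, argon; ice-water; Sephadex LH-20, degassed MeOH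
Reagents that add atoms: none
Why: In the BBr3 cleavage of aryl methyl ethers, bromide attacks the methyl carbon of the boron-complexed ether in an SN2 step, so only O–CH3 bonds break and the six diaryl ether bonds, which offer no sp3 carbon, persist.

Compound list
1 | syringaldehyde (4-hydroxy-3,5-dimethoxybenzaldehyde) | COc1cc(C=O)cc(OC)c1O | starting material
2 | 4-(benzyloxy)-3,5-dimethoxybenzaldehyde | COc1cc(C=O)cc(OC)c1OCc1ccccc1 | intermediate
3 | 4-(benzyloxy)-3,5-dimethoxyphenyl formate | COc1cc(OC=O)cc(OC)c1OCc1ccccc1 | intermediate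
4 | 4-(benzyloxy)-3,5-dimethoxyphenol | COc1cc(O)cc(OC)c1OCc1ccccc1 | intermediate
5 | dimethyl chloromalonate | COC(=O)C(Cl)C(=O)OC | starting material
6 | dimethyl 2-[4-(benzyloxy)-3,5-dimethoxyphenoxy]malonate | COC(=O)C(Oc1cc(OC)c(OCc2ccccc2)c(OC)c1)C(=O)OC | intermediate
7 | dimethyl 3-oxopentanedioate | COC(=O)CC(=O)CC(=O)OC | starting material
8 | dimethyl 2-{2-[4-(benzyloxy)-3,5-dimethoxyphenoxy]-3-methoxy-3-oxopropanoyl}-3-oxopentanedioate (enolised, configurationally labile) | COC(=O)CC(=O)C(C(=O)OC)C(=O)C(Oc1cc(OC)c(OCc2ccccc2)c(OC)c1)C(=O)OC | intermediate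
9 | dimethyl 5-[4-(benzyloxy)-3,5-dimethoxyphenoxy]-2,4,6-trihydroxybenzene-1,3-dicarboxylate | COC(=O)c1c(O)c(C(=O)OC)c(O)c(Oc2cc(OC)c(OCc3ccccc3)c(OC)c2)c1O | intermediate
10 | 5-[4-(benzyloxy)-3,5-dimethoxyphenoxy]-2,4,6-trihydroxybenzene-1,3-dicarboxylic acid | OC(=O)c1c(O)c(C(O)=O)c(O)c(Oc2cc(OC)c(OCc3ccccc3)c(OC)c2)c1O | intermediate
11 | 2-[4-(benzyloxy)-3,5-dimethoxyphenoxy]benzene-1,3,5-triol | Oc1cc(O)c(Oc2cc(OC)c(OCc3ccccc3)c(OC)c2)c(O)c1 | intermediate
12 | 2-(benzyloxy)-1,3-dimethoxy-5-(2,4,6-trimethoxyphenoxy)benzene | COc1cc(OC)c(Oc2cc(OC)c(OCc3ccccc3)c(OC)c2)c(OC)c1 | intermediate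
13 | 2,6-dimethoxy-4-(2,4,6-trimethoxyphenoxy)phenol | COc1cc(OC)c(Oc2cc(OC)c(O)c(OC)c2)c(OC)c1 | intermediate
14 | 4-bromo-2,6-dimethoxyphenol | COc1cc(Br)cc(OC)c1O | starting material
15 | 2-(benzyloxy)-5-bromo-1,3-dimethoxybenzene | COc1cc(Br)cc(OC)c1OCc1ccccc1 | intermediate
16 | [4-(benzyloxy)-3,5-dimethoxyphenyl]lithium | [Li]c1cc(OC)c(OCc2ccccc2)c(OC)c1 | intermediate
17 | lithium [4-(benzyloxy)-3,5-dimethoxyphenyl]triisopropoxyborate | [Li+].CC(C)O[B-](OC(C)C)(OC(C)C)c1cc(OC)c(OCc2ccccc2)c(OC)c1 | intermediate
18 | [4-(benzyloxy)-3,5-dimethoxyphenyl]boronic acid | OB(O)c1cc(OC)c(OCc2ccccc2)c(OC)c1 | intermediate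
19 | 2,3,4-trimethoxybenzaldehyde | COc1ccc(C=O)c(OC)c1OC | starting material
20 | 2,3,4-trimethoxyphenyl formate | COc1ccc(OC=O)c(OC)c1OC | intermediate
21 | 2,3,4-trimethoxyphenol | COc1ccc(O)c(OC)c1OC | intermediate
22 | 6-iodo-2,3,4-trimethoxyphenol | COc1cc(I)c(O)c(OC)c1OC | intermediate
23 | 2-[4-(benzyloxy)-3,5-dimethoxyphenoxy]-1-iodo-3,4,5-trimethoxybenzene | COc1cc(I)c(Oc2cc(OC)c(OCc3ccccc3)c(OC)c2)c(OC)c1OC | intermediate
24 | (3,4,5-trimethoxyphenyl)boronic acid | COc1cc(B(O)O)cc(OC)c1OC | starting material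
25 | 5-bromo-1,3-dimethoxy-2-(3,4,5-trimethoxyphenoxy)benzene | COc1cc(Br)cc(OC)c1Oc1cc(OC)c(OC)c(OC)c1 | intermediate
26 | [3,5-dimethoxy-4-(3,4,5-trimethoxyphenoxy)phenyl]lithium | [Li]c1cc(OC)c(Oc2cc(OC)c(OC)c(OC)c2)c(OC)c1 | intermediate
27 | lithium [3,5-dimethoxy-4-(3,4,5-trimethoxyphenoxy)phenyl]triisopropoxyborate | [Li+].CC(C)O[B-](OC(C)C)(OC(C)C)c1cc(OC)c(Oc2cc(OC)c(OC)c(OC)c2)c(OC)c1 | intermediate
28 | [3,5-dimethoxy-4-(3,4,5-trimethoxyphenoxy)phenyl]boronic acid | OB(O)c1cc(OC)c(Oc2cc(OC)c(OC)c(OC)c2)c(OC)c1 | intermediate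
29 | 5-bromovanillin (3-bromo-4-hydroxy-5-methoxybenzaldehyde) | COc1cc(C=O)cc(Br)c1O | starting material
30 | 3-bromo-4-[3,5-dimethoxy-4-(3,4,5-trimethoxyphenoxy)phenoxy]-5-methoxybenzaldehyde | COc1cc(C=O)cc(Br)c1Oc1cc(OC)c(Oc2cc(OC)c(OC)c(OC)c2)c(OC)c1 | intermediate
31 | 3-bromo-4-[3,5-dimethoxy-4-(3,4,5-trimethoxyphenoxy)phenoxy]-5-methoxyphenyl formate | COc1cc(OC=O)cc(Br)c1Oc1cc(OC)c(Oc2cc(OC)c(OC)c(OC)c2)c(OC)c1 | intermediate
32 | 3-bromo-4-[3,5-dimethoxy-4-(3,4,5-trimethoxyphenoxy)phenoxy]-5-methoxyphenol | COc1cc(O)cc(Br)c1Oc1cc(OC)c(Oc2cc(OC)c(OC)c(OC)c2)c(OC)c1 | intermediate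
33 | 1-bromo-2-[3,5-dimethoxy-4-(3,4,5-trimethoxyphenoxy)phenoxy]-3,5-dimethoxybenzene | COc1cc(OC)c(Oc2cc(OC)c(Oc3cc(OC)c(OC)c(OC)c3)c(OC)c2)c(Br)c1 | intermediate
34 | 2-(benzyloxy)-5-{6-[2,6-dimethoxy-4-(2,4,6-trimethoxyphenoxy)phenoxy]-2,3,4-trimethoxyphenoxy}-1,3-dimethoxybenzene | COc1cc(OC)c(Oc2cc(OC)c(Oc3cc(OC)c(OC)c(OC)c3Oc3cc(OC)c(OCc4ccccc4)c(OC)c3)c(OC)c2)c(OC)c1 | intermediate
35 | 4-{6-[2,6-dimethoxy-4-(2,4,6-trimethoxyphenoxy)phenoxy]-2,3,4-trimethoxyphenoxy}-2,6-dimethoxyphenol | COc1cc(OC)c(Oc2cc(OC)c(Oc3cc(OC)c(OC)c(OC)c3Oc3cc(OC)c(O)c(OC)c3)c(OC)c2)c(OC)c1 | intermediate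
36 | heptadeca-O-methyl ether of the target (rings A–G) | COc1cc(OC)c(Oc2cc(OC)c(Oc3cc(OC)c(OC)c(OC)c3Oc3cc(OC)c(Oc4cc(OC)cc(OC)c4Oc4cc(OC)c(Oc5cc(OC)c(OC)c(OC)c5)c(OC)c4)c(OC)c3)c(OC)c2)c(OC)c1 | intermediate
37 | CNP0351377.0, seven-ring phlorotannin with rings A–G linked as in the lettering remark | Oc1cc(O)c(Oc2cc(O)c(Oc3cc(O)c(O)c(O)c3Oc3cc(O)c(Oc4cc(O)cc(O)c4Oc4cc(O)c(Oc5cc(O)c(O)c(O)c5)c(O)c4)c(O)c3)c(O)c2)c(O)c1 | target

Total step count: 21. Longest linear sequence: 11 steps (steps 1–7 and 18–21).

Steps most likely to fail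

First, step 4 (bears the label).
- What may go wrong: the crossed condensation may stall. The malonate may be parked as its unreactive enolate, the oxoglutarate may condense with itself, or the sequence may rest at the open-chain or pyranone stage instead of funnelling into the arene.
- The fallback uses only known chemistry, sets out from bromide 15 and comes back at 12. It gives up ring construction in favour of a C–O coupling.
- Commercial 2,4,6-trimethoxybenzaldehyde is oxidised with mCPBA (Baeyer–Villiger) to 2,4,6-trimethoxyphenyl formate F1.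
- Methanolysis (K2CO3, MeOH) gives 2,4,6-trimethoxyphenol F2.
- This di-ortho-substituted phenol is joined to the unhindered bromide 15 by Ullmann ether synthesis (CuI, picolinic acid, K3PO4, DMSO, 100 °C, argon) to give 12 directly.

Second, step 20 (step 18 is the same kind of union but has the more reactive iodide).
- What may go wrong: oxidative addition of the copper phenoxide to a bromide shielded by a two-ring aryloxy group may be so slow that hydrodebromination of 33 and oxidative decay of the electron-rich phenoxide of 35 win.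
- The fallback sets out from 35 and comes back at 36. It inserts ring E alone and moves the last union to the unhindered E C2–O–F C1 bond.
- 5-Bromovanillin 29 is benzylated (BnBr, K2CO3) to 4-(benzyloxy)-3-bromo-5-methoxybenzaldehyde F3.
- Oxidation with mCPBA gives 4-(benzyloxy)-3-bromo-5-methoxyphenyl formate F4, and methanolysis gives 4-(benzyloxy)-3-bromo-5-methoxyphenol F5.
- Methylation (MeI, K2CO3) gives 2-(benzyloxy)-1-bromo-3,5-dimethoxybenzene F6.
- This small bromide has only a slim benzyloxy group as ortho neighbour and can be used in threefold excess. It is coupled with 35 (CuI, picolinic acid, K3PO4, DMSO) to the five-ring benzyl ether F7.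
- Hydrogenolysis (H2, Pd/C) gives the five-ring phenol F8, and a last Ullmann coupling with the unhindered bromide 25 gives 36.

Third, step 21.
- What may go wrong: ether cleavage may remain incomplete because partly demethylated boron aryloxides drop out of solution, and the free polyphenol may be lost to air oxidation during isolation.
- The fallback sets out from 36 and comes back at 37. It replaces direct isolation by a derivatise, purify and release sequence.
- The crude product of the BBr3 treatment is acetylated at once (Ac2O, pyridine, argon) to the heptadecaacetate F9, which is air-stable, soluble and can be chromatographed on silica.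
- Under-cleaved fractions can therefore be separated and returned to BBr3.
- Transesterification of pure F9 (NaOMe cat., degassed MeOH, argon, then acidic ion-exchange resin) releases 37.

Further compounds
F1 | step 4 | 2,4,6-trimethoxyphenyl formate | O=COc1c(OC)cc(OC)cc1OC
F2 | step 4 | 2,4,6-trimethoxyphenol | Oc1c(OC)cc(OC)cc1OC
F3 | step 20 | 4-(benzyloxy)-3-bromo-5-methoxybenzaldehyde | O=Cc1cc(Br)c(OCc2ccccc2)c(OC)c1
F4 | step 20 | 4-(benzyloxy)-3-bromo-5-methoxyphenyl formate | O=COc1cc(Br)c(OCc2ccccc2)c(OC)c1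
F5 | step 20 | 4-(benzyloxy)-3-bromo-5-methoxyphenol | Oc1cc(Br)c(OCc2ccccc2)c(OC)c1
F6 | step 20 | 2-(benzyloxy)-1-bromo-3,5-dimethoxybenzene | COc1cc(Br)c(OCc2ccccc2)c(OC)c1
F7 | step 20 | five-ring benzyl ether (rings A–E, E C2–OBn, all other phenols as OMe) | COc1cc(OC)c(Oc2cc(OC)c(Oc3cc(OC)c(OC)c(OC)c3Oc3cc(OC)c(Oc4cc(OC)cc(OC)c4OCc4ccccc4)c(OC)c3)c(OC)c2)c(OC)c1
F8 | step 20 | five-ring phenol (rings A–E, E C2–OH, all other phenols as OMe) | COc1cc(OC)c(Oc2cc(OC)c(Oc3cc(OC)c(OC)c(OC)c3Oc3cc(OC)c(Oc4cc(OC)cc(OC)c4O)c(OC)c3)c(OC)c2)c(OC)c1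
F9 | step 21 | heptadecaacetate of the target | CC(=O)Oc1cc(OC(C)=O)c(Oc2cc(OC(C)=O)c(Oc3cc(OC(C)=O)c(OC(C)=O)c(OC(C)=O)c3Oc3cc(OC(C)=O)c(Oc4cc(OC(C)=O)cc(OC(C)=O)c4Oc4cc(OC(C)=O)c(Oc5cc(OC(C)=O)c(OC(C)=O)c(OC(C)=O)c5)c(OC(C)=O)c4)c(OC(C)=O)c3)c(OC(C)=O)c2)c(OC(C)=O)c1
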